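**Strategy.** The cyclohexane ring is cut into a two-carbon and a four-carbon piece (ring numbered as 7-oxabicyclo[4.1.0]heptane, C1 = methyl-bearing epoxide carbon). C4–C5, the side-chain carbon and its acetoxy neighbour, come from an (E)-enone, so their trans relationship is an alkene geometry. C6–C1–C2–C3 come from a 4-acetoxy-1-methoxy-2-methyl-3-silyloxy diene that masks the C2 ketone and already carries the C3 acetoxy group. One catalytic asymmetric Diels–Alder reaction closes the ring and sets C3, C4 and C5. The dienophile's acetyl group is a latent acetoxy group (Baeyer–Villiger, retention) and its alkynyl group is the handle for the side chain. The epoxide is delivered late, syn to a temporary C2 hydroxyl.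

Key step: step 4

Remark 1: (E)-4-methoxy-3-methylbut-3-en-2-one (4) is taken as a purchasable building block; otherwise it is available from butanone by formylation and O-methylation.
Remark 2: the absolute sense of the two catalyst-controlled steps (4 and 9) is assigned from the accepted models of these catalyst classes and has not been derived here; the antipodal catalyst or ligand serves if a pilot run shows the opposite sense.

Step 1
Reactants: 1 3-(trimethylsilyl)prop-2-ynal; 2 1-(triphenyl-λ5-phosphanylidene)propan-2-one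
Product: 3 (E)-6-(trimethylsilyl)hex-3-en-5-yn-2-one
Conditions: CH2Cl2, rt
Reagents that add atoms: none
Why: Wittig olefination with a stabilised ylide should give the (E)-enone, which fixes the later trans C4/C5 relationship.

Step 2
Reactants: 4 (E)-4-methoxy-3-methylbut-3-en-2-one
Product: 5 (E)-4-methoxy-3-methyl-2-oxobut-3-en-1-yl acetate
Conditions: Mn(OAc)3·2H2O, benzene, reflux
Reagents that add atoms: Mn(OAc)3, [Mn+3].CC(=O)[O-].CC(=O)[O-].CC(=O)[O-]
Why: α'-Acetoxylation of an enone by trivalent manganese proceeds through the manganese enolate of the methyl ketone and should leave the vinylogous ester untouched.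

Step 3
Reactants: 5 (E)-4-methoxy-3-methyl-2-oxobut-3-en-1-yl acetate
Product: 6 (1Z,3E)-4-methoxy-3-methyl-2-[(triisopropylsilyl)oxy]buta-1,3-dien-1-yl acetate
Conditions: iPr3SiOTf, Et3N, Et2O, 0 °C
Reagents that add atoms: triisopropylsilyl trifluoromethanesulfonate, CC(C)[Si](OS(=O)(=O)C(F)(F)F)(C(C)C)C(C)C
Why: Soft enolisation toward the only α-CH2 should give the silyl enol ether, with the acetoxy group trans to the branched alkenyl substituent (Z), so that it sits "outside" on the diene.

Step 4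
Reactants: 3 (E)-6-(trimethylsilyl)hex-3-en-5-yn-2-one; 6 (1Z,3E)-4-methoxy-3-methyl-2-[(triisopropylsilyl)oxy]buta-1,3-dien-1-yl acetate
Product: 8 (1S,5S,6S)-5-acetyl-3-methyl-2-oxo-6-[(trimethylsilyl)ethynyl]cyclohex-3-en-1-yl acetate, via silyl enol ether cycloadduct 7 (not isolated)
Conditions: (S)-1-(2-methylphenyl)-3,3-diphenyltetrahydro-1H,3H-pyrrolo[1,2-c][1,3,2]oxazaborole (20 mol%), HN(SO2CF3)2 (20 mol%), CH2Cl2, −78 to −40 °C; then CF3CO2H, CH2Cl2/H2O, 0 °C
Reagents that add atoms: none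
Why: The boron Lewis acid binds the acetyl oxygen of 3, and the diene terminus that becomes C3 (β-carbon of the silyl enol ether, pushed vinylogously by the 1-methoxy group) attacks the enone β-carbon (future C4) in an asynchronous endo [4+2] cycloaddition, the second bond joining the acetyl-bearing α-carbon (future C5) to the methoxy-bearing terminus (future C6). The closest known reaction type is the chiral oxazaborolidinium-catalysed Diels–Alder reaction of 2-silyloxy and 1-alkoxy-3-silyloxy dienes with acyclic enones. The six-membered ring is closed by an intermolecular suprafacial [4+2] cycloaddition, so the (E)-geometry of 3 becomes the C4/C5 trans relationship, and the endo rule together with the (Z)-enol acetate places the C3 acetoxy group cis to the acetyl group and trans to the alkynyl group. Absolute configuration is set by the catalyst, whose aryl group shields one face of the bound enone. The step needs regioselectivity (OMe and OSi both polarise the diene toward the acetoxy-bearing terminus and should outweigh the acetoxy group) and site selectivity (the enone C=C reacts, not the silyl-capped alkyne). Acid then expels methanol and the silyl group from 7 to unveil the C6=C1–C2=O enone of 8.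

Step 5
Reactants: 8 (1S,5S,6S)-5-acetyl-3-methyl-2-oxo-6-[(trimethylsilyl)ethynyl]cyclohex-3-en-1-yl acetate
Product: 9 (1S,2R,3S)-5-methyl-4-oxo-2-[(trimethylsilyl)ethynyl]cyclohex-5-ene-1,3-diyl diacetate
Conditions: mCPBA, NaHCO3, CH2Cl2, 0 °C to rt
Reagents that add atoms: 3-chloroperbenzoic acid, OOC(=O)c1cccc(Cl)c1
Why: Baeyer–Villiger oxidation of the methyl ketone should migrate the secondary ring carbon C5 with retention, turning the acetyl group into the C5 acetate, while the electron-poor enone and the silyl alkyne resist the peracid.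

Step 6
Reactants: 9 (1S,2R,3S)-5-methyl-4-oxo-2-[(trimethylsilyl)ethynyl]cyclohex-5-ene-1,3-diyl diacetate
Product: 10 (1S,2R,3S)-2-ethynyl-5-methyl-4-oxocyclohex-5-ene-1,3-diyl diacetate
Conditions: AgNO3 (10 mol%), acetone/H2O, rt
Reagents that add atoms: none
Why: Silver-catalysed protodesilylation is specific for alkynylsilanes and should spare the acetates and the base-sensitive α-acetoxy ketone.

Step 7
Reactants: 10 (1S,2R,3S)-2-ethynyl-5-methyl-4-oxocyclohex-5-ene-1,3-diyl diacetate
Product: 12 (1S,2R,3S)-2-(1-iodoethenyl)-5-methyl-4-oxocyclohex-5-ene-1,3-diyl diacetate, via iodoboration adduct 11 (not isolated)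
Conditions: 9-iodo-9-borabicyclo[3.3.1]nonane, hexane/CH2Cl2, −20 °C; then AcOH, 0 °C
Reagents that add atoms: 9-iodo-9-borabicyclo[3.3.1]nonane, IB1C2CCCC1CCC2
Why: syn-Haloboration of a terminal alkyne places iodine on the internal carbon, and protodeboronation with acetic acid should leave the 2-iodo-1-alkene.

Step 8
Reactants: 13 4-methylpent-3-en-1-ol
Product: 14 4-methylpent-3-enal
Conditions: Dess–Martin periodinane, CH2Cl2, 0 °C; used directly
Reagents that add atoms: none
Why: Dess–Martin oxidation under near-neutral conditions should give the β,γ-unsaturated aldehyde without moving the double bond into conjugation.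

Step 9
Reactants: 12 (1S,2R,3S)-2-(1-iodoethenyl)-5-methyl-4-oxocyclohex-5-ene-1,3-diyl diacetate; 14 4-methylpent-3-enal
Product: 16 (1S,2R,3S)-2-[(3S)-3-hydroxy-6-methylhepta-1,5-dien-2-yl]-5-methyl-4-oxocyclohex-5-ene-1,3-diyl diacetate, via alkenylchromium dichloride 15 (not isolated)
Conditions: CrCl2, NiCl2 (2 mol%), (R)-N-[2-(4-isopropyl-4,5-dihydro-1,3-oxazol-2-yl)-6-methylphenyl]methanesulfonamide, Et3N, THF, rt
Reagents that add atoms: none
Why: The Nozaki–Hiyama–Kishi reaction adds the alkenylchromium species only to the aldehyde, tolerating ketone and esters, and the chiral sulfonamide ligand on chromium sets the (S) carbinol centre of the side chain.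

Step 10
Reactants: 16 (1S,2R,3S)-2-[(3S)-3-hydroxy-6-methylhepta-1,5-dien-2-yl]-5-methyl-4-oxocyclohex-5-ene-1,3-diyl diacetate; 17 angelic acid, (Z)-2-methylbut-2-enoic acid
Product: 19 (1S,2R,3S)-5-methyl-2-[(3S)-6-methyl-3-{[(2Z)-2-methylbut-2-enoyl]oxy}hepta-1,5-dien-2-yl]-4-oxocyclohex-5-ene-1,3-diyl diacetate, via mixed anhydride 18 (not isolated)
Conditions: 17, 2,4,6-trichlorobenzoyl chloride, Et3N, toluene, rt; then 16, toluene, 70 °C
Reagents that add atoms: none
Why: Yamaguchi esterification through the trichlorobenzoyl mixed anhydride acylates hindered secondary alcohols with retention at the carbinol carbon and is the standard way to install an angelate without Z-to-E isomerisation.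

Step 11
Reactants: 19 (1S,2R,3S)-5-methyl-2-[(3S)-6-methyl-3-{[(2Z)-2-methylbut-2-enoyl]oxy}hepta-1,5-dien-2-yl]-4-oxocyclohex-5-ene-1,3-diyl diacetate
Product: 20 (1S,2R,3S,4S)-4-hydroxy-5-methyl-2-[(3S)-6-methyl-3-{[(2Z)-2-methylbut-2-enoyl]oxy}hepta-1,5-dien-2-yl]cyclohex-5-ene-1,3-diyl diacetate
Conditions: NaBH4, CeCl3·7H2O, MeOH, −78 °C
Reagents that add atoms: none
Why: Luche 1,2-reduction by axial hydride attack on the all-equatorial half-chair should give the equatorial C2 alcohol, trans to the C3 acetate and on the face of the side chain, while the esters are untouched.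

Step 12
Reactants: 20 (1S,2R,3S,4S)-4-hydroxy-5-methyl-2-[(3S)-6-methyl-3-{[(2Z)-2-methylbut-2-enoyl]oxy}hepta-1,5-dien-2-yl]cyclohex-5-ene-1,3-diyl diacetate
Product: 21 (1R,2R,3S,4S,5R,6S)-2-hydroxy-1-methyl-4-[(3S)-6-methyl-3-{[(2Z)-2-methylbut-2-enoyl]oxy}hepta-1,5-dien-2-yl]-7-oxabicyclo[4.1.0]heptane-3,5-diyl diacetate
Conditions: VO(acac)2 (5 mol%), tBuOOH (decane), CH2Cl2, 0 °C to rt
Reagents that add atoms: tert-butyl hydroperoxide, CC(C)(C)OO
Why: Vanadium-catalysed hydroxyl-directed epoxidation delivers oxygen to C1 and C6 syn to the C2 hydroxyl, hence anti to both acetates, and reacts with the allylic alcohol far faster than with the side-chain alkenes.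

Step 13
Reactants: 21 (1R,2R,3S,4S,5R,6S)-2-hydroxy-1-methyl-4-[(3S)-6-methyl-3-{[(2Z)-2-methylbut-2-enoyl]oxy}hepta-1,5-dien-2-yl]-7-oxabicyclo[4.1.0]heptane-3,5-diyl diacetate
Product: 22 (1S,3S,4R,5R,6S)-1-methyl-4-[(3S)-6-methyl-3-{[(2Z)-2-methylbut-2-enoyl]oxy}hepta-1,5-dien-2-yl]-2-oxo-7-oxabicyclo[4.1.0]heptane-3,5-diyl diacetate
Conditions: Dess–Martin periodinane, NaHCO3, CH2Cl2, rt
Reagents that add atoms: none
Why: Dess–Martin oxidation of the epoxy alcohol under buffered conditions should return the C2 ketone without opening the epoxide or epimerising C3.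

**Compound list**

1 | 3-(trimethylsilyl)prop-2-ynal | C[Si](C)(C)C#CC=O | starting material
2 | 1-(triphenyl-λ5-phosphanylidene)propan-2-one | CC(=O)C=P(c1ccccc1)(c1ccccc1)c1ccccc1 | starting material
3 | (E)-6-(trimethylsilyl)hex-3-en-5-yn-2-one | CC(=O)/C=C/C#C[Si](C)(C)C | intermediate
4 | (E)-4-methoxy-3-methylbut-3-en-2-one | CO/C=C(C)/C(C)=O | starting material
5 | (E)-4-methoxy-3-methyl-2-oxobut-3-en-1-yl acetate | CO/C=C(C)/C(=O)COC(C)=O | intermediate
6 | (1Z,3E)-4-methoxy-3-methyl-2-[(triisopropylsilyl)oxy]buta-1,3-dien-1-yl acetate | CO/C=C(C)/C(O[Si](C(C)C)(C(C)C)C(C)C)=C/OC(C)=O | intermediate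
7 | (1S,4R,5R,6S)-5-acetyl-4-methoxy-3-methyl-2-[(triisopropylsilyl)oxy]-6-[(trimethylsilyl)ethynyl]cyclohex-2-en-1-yl acetate (cycloadduct, not isolated) | C[Si](C)(C)C#C[C@@H]1[C@@H](C(C)=O)[C@@H](OC)C(C)=C(O[Si](C(C)C)(C(C)C)C(C)C)[C@H]1OC(C)=O | intermediate
8 | (1S,5S,6S)-5-acetyl-3-methyl-2-oxo-6-[(trimethylsilyl)ethynyl]cyclohex-3-en-1-yl acetate | C[Si](C)(C)C#C[C@@H]1[C@@H](C(C)=O)C=C(C)C(=O)[C@H]1OC(C)=O | intermediate
9 | (1S,2R,3S)-5-methyl-4-oxo-2-[(trimethylsilyl)ethynyl]cyclohex-5-ene-1,3-diyl diacetate | C[Si](C)(C)C#C[C@@H]1[C@@H](OC(C)=O)C=C(C)C(=O)[C@H]1OC(C)=O | intermediate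
10 | (1S,2R,3S)-2-ethynyl-5-methyl-4-oxocyclohex-5-ene-1,3-diyl diacetate | C#C[C@@H]1[C@@H](OC(C)=O)C=C(C)C(=O)[C@H]1OC(C)=O | intermediate
11 | (Z)-iodoboration adduct of 10, 2-[2-(9-borabicyclo[3.3.1]nonan-9-yl)-1-iodoethenyl] compound (not isolated) | I\C(=C/B1C2CCCC1CCC2)[C@@H]1[C@@H](OC(C)=O)C=C(C)C(=O)[C@H]1OC(C)=O | intermediate
12 | (1S,2R,3S)-2-(1-iodoethenyl)-5-methyl-4-oxocyclohex-5-ene-1,3-diyl diacetate | C=C(I)[C@@H]1[C@@H](OC(C)=O)C=C(C)C(=O)[C@H]1OC(C)=O | intermediate
13 | 4-methylpent-3-en-1-ol | CC(C)=CCCO | starting material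
14 | 4-methylpent-3-enal | CC(C)=CCC=O | intermediate
15 | alkenylchromium dichloride derived from 12 (not isolated) | C=C([Cr](Cl)Cl)[C@@H]1[C@@H](OC(C)=O)C=C(C)C(=O)[C@H]1OC(C)=O | intermediate
16 | (1S,2R,3S)-2-[(3S)-3-hydroxy-6-methylhepta-1,5-dien-2-yl]-5-methyl-4-oxocyclohex-5-ene-1,3-diyl diacetate | C=C([C@@H]1[C@@H](OC(C)=O)C=C(C)C(=O)[C@H]1OC(C)=O)[C@H](CC=C(C)C)O | intermediate
17 | angelic acid, (Z)-2-methylbut-2-enoic acid | C/C=C(/C)C(=O)O | starting material
18 | (Z)-2-methylbut-2-enoic 2,4,6-trichlorobenzoic anhydride (not isolated) | C/C=C(/C)C(=O)OC(=O)c1c(Cl)cc(Cl)cc1Cl | intermediate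
19 | (1S,2R,3S)-5-methyl-2-[(3S)-6-methyl-3-{[(2Z)-2-methylbut-2-enoyl]oxy}hepta-1,5-dien-2-yl]-4-oxocyclohex-5-ene-1,3-diyl diacetate | C=C([C@@H]1[C@@H](OC(C)=O)C=C(C)C(=O)[C@H]1OC(C)=O)[C@H](CC=C(C)C)OC(=O)/C(C)=C\C | intermediate
20 | (1S,2R,3S,4S)-4-hydroxy-5-methyl-2-[(3S)-6-methyl-3-{[(2Z)-2-methylbut-2-enoyl]oxy}hepta-1,5-dien-2-yl]cyclohex-5-ene-1,3-diyl diacetate | C=C([C@@H]1[C@@H](OC(C)=O)C=C(C)[C@H](O)[C@H]1OC(C)=O)[C@H](CC=C(C)C)OC(=O)/C(C)=C\C | intermediate
21 | (1R,2R,3S,4S,5R,6S)-2-hydroxy-1-methyl-4-[(3S)-6-methyl-3-{[(2Z)-2-methylbut-2-enoyl]oxy}hepta-1,5-dien-2-yl]-7-oxabicyclo[4.1.0]heptane-3,5-diyl diacetate | C=C([C@@H]1[C@@H](OC(C)=O)[C@@H]2O[C@]2(C)[C@H](O)[C@H]1OC(C)=O)[C@H](CC=C(C)C)OC(=O)/C(C)=C\C | intermediate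
22 | (1S,3S,4R,5R,6S)-1-methyl-4-[(3S)-6-methyl-3-{[(2Z)-2-methylbut-2-enoyl]oxy}hepta-1,5-dien-2-yl]-2-oxo-7-oxabicyclo[4.1.0]heptane-3,5-diyl diacetate | C=C([C@@H]1[C@@H](OC(C)=O)[C@@H]2O[C@]2(C)C(=O)[C@H]1OC(C)=O)[C@H](CC=C(C)C)OC(=O)/C(C)=C\C | target

**Step count and risks**

Total steps: 13. Longest linear sequence: 11 steps (steps 2, 3, 4, 5, 6, 7, 9, 10, 11, 12, 13, from 4 to 22).

Most likely to fail:

1. Step 4. The acetoxy group on the diene terminus opposes the two donor groups, so regiocontrol may erode, and silyl transfer from the diene to the catalyst may open an achiral background pathway that lowers enantioselectivity. Fallback: the C3 oxygen is introduced after the ring is made. The fallback sets out from 4 (with 3). Silylation of 4 (iPr3SiOTf, Et3N) should give the acetoxy-free diene (E)-[(4-methoxy-3-methylbuta-1,3-dien-2-yl)oxy]tri(propan-2-yl)silane F1. The same catalysed cycloaddition with 3 should give the silyl enol ether cycloadduct lacking the C3 acetoxy group F2, which acid converts into (4S,5S)-4-acetyl-2-methyl-5-[(trimethylsilyl)ethynyl]cyclohex-2-en-1-one F3. Baeyer–Villiger oxidation should give (1S,6R)-3-methyl-4-oxo-6-[(trimethylsilyl)ethynyl]cyclohex-2-en-1-yl acetate F4. α'-Acetoxylation with Mn(OAc)3, expected anti to the neighbouring C4 substituent, then comes back to the route at 9.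

2. Step 7. The Lewis-acidic iodoborane may deliver iodide to the enone or attack the acetates in competition with haloboration of the alkyne. Fallback: no iodoalkene is made. The fallback sets out from 10 (with 14). Direct reductive coupling of the terminal alkyne with the aldehyde (CrCl2, catalytic NiCl2, PPh3, H2O, DMF), known to give 2-substituted allylic alcohols, should give 16 together with its C8 epimer, (1S,2R,3S)-2-[(3R)-3-hydroxy-6-methylhepta-1,5-dien-2-yl]-5-methyl-4-oxocyclohex-5-ene-1,3-diyl diacetate F5. After separation, 16 goes on through step 10, and F5 is esterified with 17 under Mitsunobu conditions (PPh3, diisopropyl azodicarboxylate) with inversion, so both epimers come back to the route at 19.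

3. Step 9. Divalent chromium may reduce the α-acetoxy enone by single-electron transfer, the amine base may isomerise aldehyde 14 into conjugation, and ligand control at C8 may be weak. Fallback: the carbinol centre is set by a chiral allylborane instead. The fallback sets out from 12. Formylation catalysed by zerovalent palladium (Pd(PPh3)4, CO, Bu3SnH, THF, 50 °C) should give the enal (1S,2R,3S)-5-methyl-4-oxo-2-(3-oxoprop-1-en-2-yl)cyclohex-5-ene-1,3-diyl diacetate F6. Asymmetric allylboration with (−)-B-allyldiisopinocampheylborane at −78 °C, selective for the aldehyde, should give (1S,2R,3S)-2-[(3S)-3-hydroxyhexa-1,5-dien-2-yl]-5-methyl-4-oxocyclohex-5-ene-1,3-diyl diacetate F7. Cross-metathesis with 2-methylbut-2-ene (second-generation Grubbs catalyst) then comes back to the route at 16.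

**Further compounds**

F1 | step 4 | (E)-[(4-methoxy-3-methylbuta-1,3-dien-2-yl)oxy]tri(propan-2-yl)silane | CO/C=C(C)/C(=C)O[Si](C(C)C)(C(C)C)C(C)C
F2 | step 4 | 1-{6-methoxy-5-methyl-4-[(triisopropylsilyl)oxy]-2-[(trimethylsilyl)ethynyl]cyclohex-4-en-1-yl}ethan-1-one, acetyl cis to methoxy and trans to alkynyl | C[Si](C)(C)C#C[C@@H]1[C@@H](C(C)=O)[C@@H](OC)C(C)=C(O[Si](C(C)C)(C(C)C)C(C)C)C1
F3 | step 4 | (4S,5S)-4-acetyl-2-methyl-5-[(trimethylsilyl)ethynyl]cyclohex-2-en-1-one | C[Si](C)(C)C#C[C@@H]1[C@@H](C(C)=O)C=C(C)C(=O)C1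
F4 | step 4 | (1S,6R)-3-methyl-4-oxo-6-[(trimethylsilyl)ethynyl]cyclohex-2-en-1-yl acetate | C[Si](C)(C)C#C[C@@H]1[C@@H](OC(C)=O)C=C(C)C(=O)C1
F5 | step 7 | (1S,2R,3S)-2-[(3R)-3-hydroxy-6-methylhepta-1,5-dien-2-yl]-5-methyl-4-oxocyclohex-5-ene-1,3-diyl diacetate | C=C([C@@H]1[C@@H](OC(C)=O)C=C(C)C(=O)[C@H]1OC(C)=O)[C@@H](CC=C(C)C)O
F6 | step 9 | (1S,2R,3S)-5-methyl-4-oxo-2-(3-oxoprop-1-en-2-yl)cyclohex-5-ene-1,3-diyl diacetate | C=C(C=O)[C@@H]1[C@@H](OC(C)=O)C=C(C)C(=O)[C@H]1OC(C)=O
F7 | step 9 | (1S,2R,3S)-2-[(3S)-3-hydroxyhexa-1,5-dien-2-yl]-5-methyl-4-oxocyclohex-5-ene-1,3-diyl diacetate | C=C([C@@H]1[C@@H](OC(C)=O)C=C(C)C(=O)[C@H]1OC(C)=O)[C@H](CC=C)O
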